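The slow rise of the side product is what to watch in these flasks.

the same everywhere: starting complex 23 mM
- dusk: incoming ligand 46 mM; run made earlier
- autumn: incoming ligand 110 mM; run made earlier
- ash: incoming ligand 92.0 mM; time 2.5 h
- birch: incoming ligand 140 mM; time 2.5 h

| run | time / min | complex with two exchanged / % | complex with one exchanged / % | complex with three exchanged / % | starting complex / % | side product / % |
|---|---|---|---|---|---|---|
| dusk | 4.00 | 3.9 | 19.6 | 0.2 | 76.6 | 0 |
| dusk | 12.0 | 13.5 | 33.7 | 1.4 | 51.4 | 0 |
| dusk | 20.0 | 17.0 | 41.5 | 1.6 | 39.3 | 0.3 |
| dusk | 30.0 | 18.1 | 47.5 | 1.2 | 31.9 | 0.9 |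
| dusk | 50.0 | 18.3 | 51.8 | 1.6 | 26.5 | 0.9 |
| dusk | 60.0 | 18.1 | 52.1 | 1.2 | 25.8 | 2.2 |
| dusk | 80.0 | 18.0 | 53.5 | 1.4 | 24.9 | 2.3 |
| autumn | 10.0 | 30.3 | 38.3 | 6.4 | 26.3 | 0.6 |
| autumn | 20.0 | 34.5 | 43.8 | 6.9 | 12.8 | 2.2 |
| autumn | 30.0 | 33.8 | 44.4 | 5.8 | 10.3 | 4.4 |
| autumn | 40.0 | 33.2 | 44.5 | 6.3 | 9.5 | 6.7 |
| autumn | 50.0 | 32.7 | 43.6 | 5.8 | 9.4 | 8.6 |
| autumn | 60.0 | 31.5 | 43.2 | 5.5 | 9.1 | 10.8 |
| autumn | 80.0 | 29.8 | 41.8 | 4.7 | 8.7 | 14.1 |

(each reading ± 0.3 percentage points)

- steps under discussion: complex with one exchanged + incoming ligand <-> leaving ligand + complex with two exchanged; complex with two exchanged + incoming ligand <-> leaving ligand + complex with three exchanged; leaving ligand + complex with three exchanged -> side product; starting complex + incoming ligand <-> leaving ligand + complex with one exchanged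

1. which of these there is most of at the end, counted by the starting complex in it, ash (complex with two exchanged / side product / starting complex / complex with one exchanged)
2. which of these there is most of at the end, counted by the starting complex in it, birch (complex with two exchanged / side product / starting complex / complex with one exchanged)
3. amount of the one of these that there is most of at the end, in percent of the starting complex charged, ash
4. amount of the one of these that there is most of at the end, in percent of the starting complex charged, birch

Take the first exchange by itself. In dusk the starting complex stands at 26.5% by 50.0 min and drops 1.6 percentage points over the next 30.0 min, so by then this step in dusk stands near equilibrium.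

Add the next two exchanges. In dusk the complex with two exchanged levels off too, at 18.0% by 80.0 min, and in autumn the complex with three exchanged reads 5.8% at 50.0 min. If it sits in pre-equilibrium with the complex with two exchanged, c(leaving ligand) cancels from the rate of the last step.

Add that last step. The side product then grows in proportion to c(complex with two exchanged) times c(incoming ligand). The factor is the leak constant, the rate of side product divided by those two. In autumn the side product rises steadily by 0.116 h⁻¹. Each exchange binds one incoming ligand and the side product holds three, so in autumn 35.0 mM is bound at 50.0 min. That gives 0.0791 M⁻¹ min⁻¹. Dusk gives 0.0663 M⁻¹ min⁻¹, from a rise of 1.4 points on a scatter of 0.3 points.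

Now my own reckoning. Dusk has 23.1 mM bound at 80.0 min, and there the complex with two exchanged holds 18.4% of what has not leaked, against 35.8% in autumn at 50.0 min. Drawn linearly in the charge, ash gets a share of 30.9% and 60.3 mM free. Birch, extrapolated, gets 43.9% and 99.4 mM. If these shares and free amounts are held constant, the unleaked part decays exponentially, and the estimate for side product is 19.8% in ash and 40.4% in birch. The complex with one exchanged, scaled the same way, holds 39.8% in ash, more than the side product. In birch it holds 26.4%, less than the side product. The complex with two exchanged, from its share, is estimated at 24.8% in ash, less than the complex with one exchanged, and at 26.2% in birch, less than the side product.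

The forecast names complex with one exchanged in ash at 43% (40% to 46%) and side product in birch at 35% (31% to 39%), on this ground: “Both runs reach a fast pseudo-equilibrium, and side product then drains it slowly.” My choices are the same, but my ash number stands below the forecast's and my birch number above its range.

    complex with one exchanged + incoming ligand ⇌ leaving ligand + complex with two exchanged (K = 0.330, k = 0.0370 M⁻¹ s⁻¹)
    complex with two exchanged + incoming ligand ⇌ leaving ligand + complex with three exchanged (K = 0.0850, k = 0.0150 M⁻¹ s⁻¹)
    leaving ligand + complex with three exchanged → side product (k = 0.0170 M⁻¹ s⁻¹)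
    starting complex + incoming ligand ⇌ leaving ligand + complex with one exchanged (K = 2.10, k = 0.0260 M⁻¹ s⁻¹)

The flask gives complex with one exchanged at 42.2% in ash and side product at 35.8% in birch, both inside the forecast's ranges. Birch still has 67.2% of its incoming ligand free at the end. With the ash states at 1.25 h and 2.50 h, the leak constant gives a rise of 9 points between them, and ash shows 9 points. For birch left until 4.0 h, it gives 14 points more, and that flask reaches 49.6%, a rise of 14 points.

(Readings and results come from a simulation with constants of no real substance.)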